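## Structural features

The target is a guaiane ester: a cyclopentane (C1–C5) fused along C1–C5 to a seven-membered ring (C1, C5, C6, C7, C8, C9, C10). Guaiane numbering is used for every intermediate, with C15 the methyl on C4, C14 the methyl on C10 and C11 the carbinol carbon on C7. The only ring alkene is tetrasubstituted, between C1 and C10, so C1 is not stereogenic. Four stereocentres remain, all S: C4 and C5 are neighbours in the five-membered ring, C7 and C8 are neighbours in the seven-membered ring, and C6 separates the two pairs. H4, H5 and H7 lie on one face (α), C15 and C11 on the other (β), and the C8 oxygen is α, trans to the C11 branch. C8 carries an (E)-feruloyl ester with a free phenol, and C11 is a free tertiary alcohol 1,3 to the ester oxygen. Fragile points are the tertiary carbinol (ionisation, dehydration, retro-aldol cleavage while C8 is a ketone), the 1(10)-alkene (β,γ to C8, so it can slip into conjugation whenever C8 is a carbonyl), the cinnamate and phenol (base), and H5 in any intermediate with a C4 carbonyl. The real difficulty is the seven-membered ring with its alkene fixed at 1(10), together with the relative configuration of the two stereo-pairs across C6. The key step exploits that C1, C6, C7, C8, C9 and C10 carry C2, H, C11, oxygen, H and C14 in the pattern of a tetrasubstituted anisole: the seven-membered ring is a benzene ring plus one carbon, C5, inserted between C1 and C6, and the same carbon closes the cyclopentane through the C2–C3–C4 tether.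

## Logic of the disconnections

24 to 23: the two O–Si bonds (O11 and the phenol oxygen) are cut. Both hydroxyls must be masked while C8 is acylated, and one fluoride treatment frees both. The forward step has to spare the cinnamate ester and must not ionise C11.

23 to 18 and 21: the C8 O–acyl bond is cut. This is the convergent cut and removes the whole aromatic acid, which comes from 19 by O-silylation. The forward acylation must reach a hindered secondary alcohol without touching C8, and 21 must not acylate itself.

18 to 17: the C8–H bond is cut, giving the C8 ketone that the arene oxygen will deliver. One stereocentre is removed. The reduction has to place oxygen trans to the C11 branch and must be faster than enolisation toward C9, or the 1(10)-alkene moves.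

17 to 16: the C6–H and C7–H bonds are cut, giving the C6–C7 enone. C7 is no longer stereogenic. The forward step needs a strictly 1,4-selective hydride and protonation of C7 from the α face.

16 to 15: the C4–H and C15–H bonds are cut, giving the exocyclic C4–C15 alkene. C4 is no longer stereogenic. The hydrogenation must touch only this alkene and must come from the face of H5.

15 to 14: the C8 carbonyl is traded for its methyl enol ether. This reveals the cycloheptatriene and keeps C8 inert during C4 chemistry. The hydrolysis must protonate C9 and not C1, under acid weak enough for the silyl ether and H5.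

14 to 13: the C4–C15 double bond is cut back to the C4 ketone. This cut is placed before the unmasking of C8 so that C4 is the only carbonyl when it is methylenated and C5 stops being α to a carbonyl at the earliest point. The methylenation must be non-basic.

13 to 11 (through 12): C1–C5 and C5–C6 are cut. Both rings and the only stereocentre disappear, leaving an arene with a diazoketone side chain. The forward step needs enantioface selection by the catalyst, addition to the unsubstituted ortho bond, and a protected O11. The O11 silyl group is triethylsilyl and not a smaller one, because it must survive steps 6 to 14.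

11 to 9: the C4–C5 bond is cut (acylation of the diazo carbon by an activated acid). The activation must not release strong acid next to the benzylic silyl ether.

9 to 7, 6 and 5: the O11–Si bond, one C11–methyl bond and the C7–C11 aryl–acyl bond are cut in turn. This leaves a simple arylpropanoic acid. The acylation must go ortho to the methoxy group and para to the ring methyl, and the methyl addition must tolerate the free acid.

5 to 4, then 1 and 2: the C2–C3 bond is cut as an alkene. Both fragments are commodity chemicals; the forward steps only need a decarboxylative condensation and an alkene hydrogenation.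

## Other disconnections considered

Alternative 1: The cut is C7–C8. In the forward key step ZnBr2 would activate the C8 aldehyde of the cyclopentylidene aldehyde A2 for a carbonyl-ene reaction with its trisubstituted side-chain alkene, giving the dienol A1.
- In its favour: it would form the seven-membered ring and both C7 and C8 in one step, with the trans relationship coming from a single cyclic transition state. Here it is the better plan, since the chosen route needs two separate reductions for these centres. It also avoids diazo chemistry and a labile cycloheptatriene, and only hydration of the isopropenyl group, acylation and deprotection would follow, so it is also better in step economy after the key step.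
- Against it: a seven-membered ene closure lacks the chair organisation of the six-membered case. The aldehyde of A2 is β,γ-unsaturated and would enolise or conjugate under Lewis acid. A2 needs a tetrasubstituted exocyclic alkene of defined Z geometry beside two preset ring stereocentres, which is a longer task than the arene of the chosen route.
- Equal: both plans hold the 1(10)-alkene before the ring closes. Overall the two are likely of similar length, with the risk concentrated in the ring closure and the precursor geometry for A1, and in the post-key-step stereocontrol for the chosen plan.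

Alternative 2: The cuts are C1–C5 and C8–C9. Triflic acid would ionise the allylic alcohol A4 to a 2-methylallyl cation that adds across the furan, giving the oxygen-bridged diene A3 after loss of H1.
- In its favour: two rings and two bonds in one step from a short linear precursor. The C4 centre is set in the tether from the start and directs the bridge, and the C8 oxygen arrives with the correct configuration. On convergence and on C4 it is better than the chosen plan, which sets C4 late by hydrogenation.
- Against it: C5 emerges as an oxygen-bearing quaternary centre. The C5–O bond would have to be cleaved reductively with hydrogen delivered to the same face, through an allylic intermediate spread over C5–C7 with uncertain regio- and stereocontrol. C7 still needs a separate reduction. A non-oxygenated allyl cation can alkylate the furan without closing the second bond, strong acid threatens the tertiary allylic silyl ether, and the C10 cation can lose H9 or H14.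
- Comparison: the chosen plan makes C5 directly as a C–H stereocentre under catalyst control and uses no strong acid, at the price of more steps after the key step.

Alternative 3: The cut is C1–C5 of a ten-membered ring. BF3·OEt2 would open the epoxide of the epoxy-macrocycle A6 with transannular attack of C1 on C5, giving the hydroxy dienone A5.
- In its favour: it is the shortest way to the bicycle; all fifteen carbons, the C8 carbonyl and the 1(10)-alkene would be in place after two operations on a terpenoid macrocycle. In step economy to the skeleton it is clearly better.
- Against it: the parent macrocycle is achiral and has two similar trisubstituted alkenes, so A6 must be made regio- and enantioselectively. The C10 cation can lose different protons or be trapped. The C4 hydroxyl must be replaced by hydrogen on the same face. The 7(11)-en-8-one must be turned into the 11-hydroxy-7H-8-ol by an oxidation and two reductions.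
- Equal: C4, C7 and C8 are set after the key step by substrate control, as in the chosen plan. The difference is that the chosen plan fixes the absolute configuration with a chiral catalyst and needs no oxygen removed.

Key step: step 7

Assumption: in step 7 whichever ligand antipode favours the (5R) product is taken; the sense of induction cannot be predicted for this substitution pattern.
Remark: the descriptor of C5 changes along the route (R in 13 and 16, S elsewhere) only because the CIP ranking of its neighbours changes; the spatial arrangement at C5 is the same from 13 to 24.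

Step 1
Reactants: 1 4-methoxy-2-methylbenzaldehyde; 2 malonic acid
Product: 4 (2E)-3-(4-methoxy-2-methylphenyl)prop-2-enoic acid, via arylidenemalonic acid 3 (not isolated)
Conditions: pyridine, piperidine (0.1 equiv), 100 °C
Reagents that add atoms: none
Why: Doebner–Knoevenagel condensation; the aldehyde condenses with the malonic methylene to 3, which loses CO2 in hot pyridine to the conjugated (E)-acid.

Step 2
Reactants: 4 (2E)-3-(4-methoxy-2-methylphenyl)prop-2-enoic acid
Product: 5 3-(4-methoxy-2-methylphenyl)propanoic acid
Conditions: H2 (1 atm), 10% Pd/C, EtOAc, rt
Reagents that add atoms: none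
Why: Heterogeneous hydrogenation of the cinnamic alkene; arene, ether and acid are inert at 1 atm and room temperature.

Step 3
Reactants: 5 3-(4-methoxy-2-methylphenyl)propanoic acid
Product: 6 3-(5-acetyl-4-methoxy-2-methylphenyl)propanoic acid
Conditions: AcCl (1.3 equiv), AlCl3 (3.2 equiv), CH2Cl2, 0 °C; ice/aq. HCl
Reagents that add atoms: acetyl chloride, CC(=O)Cl
Why: Friedel–Crafts acylation ortho to the methoxy group and para to the ring methyl; the other ortho position is flanked on both sides and the remaining position is meta to both donors, which also keeps indanone closure of the side chain slow, and 0 °C limits O-demethylation by AlCl3.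

Step 4
Reactants: 6 3-(5-acetyl-4-methoxy-2-methylphenyl)propanoic acid
Product: 7 3-[5-(2-hydroxypropan-2-yl)-4-methoxy-2-methylphenyl]propanoic acid
Conditions: MeMgBr (3.5 equiv), THF, −10 °C → rt; H2O, citric acid to pH 4–5, 0 °C
Reagents that add atoms: methylmagnesium bromide, C[Mg]Br
Why: Grignard addition; the first equivalent forms the unreactive magnesium carboxylate and the excess adds to the aryl ketone, and the cold, weakly acidic work-up avoids dehydration of the electron-rich cumyl alcohol.

Step 5
Reactants: 7 3-[5-(2-hydroxypropan-2-yl)-4-methoxy-2-methylphenyl]propanoic acid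
Product: 9 3-{4-methoxy-2-methyl-5-[2-(triethylsilyloxy)propan-2-yl]phenyl}propanoic acid, via bis-silyl ester 8 (not isolated)
Conditions: Et3SiOTf (2.3 equiv), 2,6-lutidine (3 equiv), CH2Cl2, −78 → 0 °C; then MeOH/H2O, rt; pH 5 buffer
Reagents that add atoms: triethylsilyl trifluoromethanesulfonate, CC[Si](CC)(CC)OS(=O)(=O)C(F)(F)F
Why: Silyl triflate silylation of a hindered tertiary alcohol; the acid is silylated too (8) and the labile silyl ester is solvolysed selectively. Triethylsilyl is used because this ether must outlast the aqueous acid of step 9 and block O–H insertion in step 7.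

Step 6
Reactants: 9 3-{4-methoxy-2-methyl-5-[2-(triethylsilyloxy)propan-2-yl]phenyl}propanoic acid
Product: 11 1-diazo-4-{4-methoxy-2-methyl-5-[2-(triethylsilyloxy)propan-2-yl]phenyl}butan-2-one, via mixed carbonic anhydride 10 (not isolated)
Conditions: i-BuOCOCl (1.1 equiv), N-methylmorpholine (1.1 equiv), THF, −20 °C; then CH2N2 (3 equiv, Et2O, blast shield), −20 → 0 °C
Reagents that add atoms: diazomethane, C=[N+]=[N-]
Why: Acylation of diazomethane by a mixed carbonic anhydride (first stage of an Arndt–Eistert sequence); the base-buffered activation releases no HCl near the benzylic silyl ether, and the carbonate leaving group takes up the proton so no chloromethyl ketone forms.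

Step 7
Reactants: 11 1-diazo-4-{4-methoxy-2-methyl-5-[2-(triethylsilyloxy)propan-2-yl]phenyl}butan-2-one
Product: 13 (5R)-8-methoxy-11-(triethylsilyloxy)-15-norguaia-1(10),6,8-trien-4-one, via norcaradiene 12 (not isolated)
Conditions: [Cu(MeCN)4]PF6 (5 mol%), C2-symmetric 2,2'-(propane-2,2-diyl)bis(4-phenyl-4,5-dihydro-1,3-oxazole) (6 mol%, enantiomer as required for (5R)-13), NaB[3,5-(CF3)2C6H3]4 (6 mol%), CH2Cl2, 40 °C, 11 added over 3 h at high dilution; filtration through deactivated silica, used at once
Reagents that add atoms: none
Why: The complex of monovalent copper with the chiral bis(oxazoline) decomposes the diazoketone with loss of N2 to an electrophilic copper carbene at C5. The carbene adds to the C1–C6 π-bond of the arene (intramolecular cyclopropanation) to give norcaradiene 12, which opens by thermal disrotatory 6π electrocyclisation, breaking C1–C6, to cycloheptatriene 13. The closest known reaction type is the intramolecular Buchner reaction of 1-diazo-4-arylbutan-2-ones to 3,8a-dihydroazulen-1(2H)-ones, including enantioselective copper–bis(oxazoline) versions. The cyclopentanone closes by C1–C5 bond formation through the three-atom tether (attack at the ipso carbon, the only bond the tether reaches without strain); the seven-membered ring is not formed by cyclisation but by ring expansion as C5 is inserted between C1 and C6. C5, the only stereocentre of 13, is fixed in the cyclopropanation, where the ligand decides which face of the C1–C6 bond meets the carbene; C1 and C6 of 12 follow from the cis fusions and vanish on opening. Regioselectivity rests on the C10 methyl, which blocks the other ortho bond, and on the methoxy group para to C1, which makes the ipso carbon the most nucleophilic. The O11 silyl ether excludes O–H insertion, slow addition suppresses carbene dimerisation, and the absence of acid and base keeps H5 (α to the C4 carbonyl) in place. The arene substituents arrive as the C10 methyl, the C8 enol ether and the C7 branch, with the 1(10)-alkene already present.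

Step 8
Reactants: 13 (5R)-8-methoxy-11-(triethylsilyloxy)-15-norguaia-1(10),6,8-trien-4-one
Product: 14 (5S)-8-methoxy-11-(triethylsilyloxy)guaia-1(10),4(15),6,8-tetraene
Conditions: Cp2Ti(μ-Cl)(μ-CH2)AlMe2 (1.3 equiv), pyridine (2 equiv), THF/toluene, −40 → 0 °C; 0.1 M aq. NaOH, −20 °C; basic alumina
Reagents that add atoms: titanocene methylidene–chlorodimethylaluminium adduct, C=[Ti](C1C=CC=C1)C1C=CC=C1.C[Al](C)Cl
Why: Carbonyl methylenation by a titanium methylidene (oxatitanacyclobutane, then loss of Cp2Ti=O), a non-basic Wittig equivalent that converts enolisable ketones without epimerisation. It is run on the fresh azulenone while C4 is the only carbonyl, so that C5 stops being α to a ketone before any acid or base is met.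

Step 9
Reactants: 14 (5S)-8-methoxy-11-(triethylsilyloxy)guaia-1(10),4(15),6,8-tetraene
Product: 15 (5S)-11-(triethylsilyloxy)guaia-1(10),4(15),6-trien-8-one
Conditions: oxalic acid (5% aq.), THF, 0 °C; aq. NaHCO3
Reagents that add atoms: water, O
Why: Acid hydrolysis of a dienol methyl ether; kinetic protonation at C9 gives the C8 oxocarbenium ion, water adds and methanol leaves, so the 1(10)-alkene stays out of conjugation and C6–C7 becomes the enone alkene. The weak acid is chosen to spare the tertiary silyl ether and H5.

Step 10
Reactants: 15 (5S)-11-(triethylsilyloxy)guaia-1(10),4(15),6-trien-8-one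
Product: 16 (4S,5R)-11-(triethylsilyloxy)guaia-1(10),6-dien-8-one
Conditions: RhCl(PPh3)3 (10 mol%), H2 (1 atm), toluene, rt
Reagents that add atoms: none
Why: Homogeneous hydrogenation that reduces only the 1,1-disubstituted exocyclic alkene, the trisubstituted enone and the tetrasubstituted 1(10)-alkene being too hindered to bind rhodium. H2 should reach C4 from the α face, the face of H5, because C6 and the seven-membered ring cover the β face, which leaves C15 β and H4 cis to H5.

Step 11
Reactants: 16 (4S,5R)-11-(triethylsilyloxy)guaia-1(10),6-dien-8-one
Product: 17 (4S,5S,7R)-11-(triethylsilyloxy)guai-1(10)-en-8-one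
Conditions: [(Ph3P)CuH]6 (0.4 equiv), H2O (5 equiv), degassed toluene, rt
Reagents that add atoms: none
Why: Conjugate reduction by a phosphine copper hydride; hydride adds to C6 and the copper enolate is protonated at C7 by water. Protonation is expected from the α face, away from the cyclopentane and its β methyl, which is also the more stable arrangement with the C7 branch pseudo-equatorial and cis to C4 across C6.

Step 12
Reactants: 17 (4S,5S,7R)-11-(triethylsilyloxy)guai-1(10)-en-8-one
Product: 18 (4S,5S,7S,8S)-11-(triethylsilyloxy)guai-1(10)-en-8-ol
Conditions: Li (4 equiv), NH3(l)/THF, t-BuOH (2 equiv), −78 °C; solid NH4Cl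
Reagents that add atoms: none
Why: Dissolving-metal reduction (ketyl radical anion, then carbanion protonated with oxygen pseudo-equatorial) should give the more stable alcohol, trans to the bulky C7 branch, as in the menthone-to-menthol case. Hydride reagents are avoided because a bulky equatorial neighbour steers them toward the cis alcohol, and electron transfer is faster than enolisation, so the alkene stays at 1(10).

Step 13
Reactants: 19 ferulic acid
Product: 21 (2E)-3-[4-(tert-butyldimethylsilyloxy)-3-methoxyphenyl]prop-2-enoic acid, via silyl ester 20 (not isolated)
Conditions: t-BuMe2SiCl (2.4 equiv), imidazole (5 equiv), DMF, rt; then AcOH/THF/H2O (3:1:1), rt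
Reagents that add atoms: tert-butyl(chloro)dimethylsilane, CC(C)(C)[Si](C)(C)Cl
Why: Silylation of both acidic hydroxyls, then selective hydrolysis of the much more labile silyl ester; the masked phenol cannot be acylated when the acid is activated.

Step 14
Reactants: 18 (4S,5S,7S,8S)-11-(triethylsilyloxy)guai-1(10)-en-8-ol; 21 (2E)-3-[4-(tert-butyldimethylsilyloxy)-3-methoxyphenyl]prop-2-enoic acid
Product: 23 (4S,5S,7S,8S)-11-(triethylsilyloxy)guai-1(10)-en-8-yl (2E)-3-[4-(tert-butyldimethylsilyloxy)-3-methoxyphenyl]prop-2-enoate, via mixed aroyl anhydride 22 (not isolated)
Conditions: 21 (1.5 equiv), 2,4,6-trichlorobenzoyl chloride (1.5 equiv), Et3N (2 equiv), toluene, rt; then 18, DMAP (2 equiv), toluene, 50 °C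
Reagents that add atoms: none
Why: Yamaguchi esterification; DMAP attacks 22 at the less hindered cinnamoyl carbonyl and the acylpyridinium ion acylates the hindered C8 alcohol with retention at C8, while the silylated tertiary O11 cannot compete.

Step 15
Reactants: 23 (4S,5S,7S,8S)-11-(triethylsilyloxy)guai-1(10)-en-8-yl (2E)-3-[4-(tert-butyldimethylsilyloxy)-3-methoxyphenyl]prop-2-enoate
Product: 24 (4S,5S,7S,8S)-11-hydroxyguai-1(10)-en-8-yl (2E)-3-(4-hydroxy-3-methoxyphenyl)prop-2-enoate
Conditions: Bu4NF (5 equiv), AcOH (5 equiv), THF, 0 °C → rt
Reagents that add atoms: none
Why: Fluoride-induced cleavage of both silyl ethers; acetic acid keeps the phenoxide and alkoxide protonated, so the cinnamate is neither cleaved nor transferred and the tertiary alcohol never meets strong acid.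

## Compound list

1 | 4-methoxy-2-methylbenzaldehyde | COc1ccc(C=O)c(C)c1 | starting material
2 | malonic acid | OC(=O)CC(=O)O | starting material
3 | 2-[(4-methoxy-2-methylphenyl)methylidene]propanedioic acid (not isolated) | COc1ccc(C=C(C(=O)O)C(=O)O)c(C)c1 | intermediate
4 | (2E)-3-(4-methoxy-2-methylphenyl)prop-2-enoic acid | COc1ccc(/C=C/C(=O)O)c(C)c1 | intermediate
5 | 3-(4-methoxy-2-methylphenyl)propanoic acid | COc1ccc(CCC(=O)O)c(C)c1 | intermediate
6 | 3-(5-acetyl-4-methoxy-2-methylphenyl)propanoic acid | COc1cc(C)c(CCC(=O)O)cc1C(C)=O | intermediate
7 | 3-[5-(2-hydroxypropan-2-yl)-4-methoxy-2-methylphenyl]propanoic acid | COc1cc(C)c(CCC(=O)O)cc1C(C)(C)O | intermediate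
8 | triethylsilyl 3-{4-methoxy-2-methyl-5-[2-(triethylsilyloxy)propan-2-yl]phenyl}propanoate (not isolated) | COc1cc(C)c(CCC(=O)O[Si](CC)(CC)CC)cc1C(C)(C)O[Si](CC)(CC)CC | intermediate
9 | 3-{4-methoxy-2-methyl-5-[2-(triethylsilyloxy)propan-2-yl]phenyl}propanoic acid | COc1cc(C)c(CCC(=O)O)cc1C(C)(C)O[Si](CC)(CC)CC | intermediate
10 | mixed anhydride of 9 with isobutyl hydrogen carbonate (not isolated) | COc1cc(C)c(CCC(=O)OC(=O)OCC(C)C)cc1C(C)(C)O[Si](CC)(CC)CC | intermediate
11 | 1-diazo-4-{4-methoxy-2-methyl-5-[2-(triethylsilyloxy)propan-2-yl]phenyl}butan-2-one | [N-]=[N+]=CC(=O)CCc1cc(C(C)(C)O[Si](CC)(CC)CC)c(OC)cc1C | intermediate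
12 | norcaradiene valence isomer of 13: C5 bridges C1 and C6 as a cyclopropane, H5 and H6 trans on the three-membered ring (not isolated) | O=C1CC[C@@]23C(C)=CC(OC)=C(C(C)(C)O[Si](CC)(CC)CC)[C@@H]2[C@@H]13 | intermediate
13 | (5R)-8-methoxy-11-(triethylsilyloxy)-15-norguaia-1(10),6,8-trien-4-one, that is (8aR)-6-methoxy-4-methyl-7-[2-(triethylsilyloxy)propan-2-yl]-3,8a-dihydroazulen-1(2H)-one | O=C1CCC2=C(C)C=C(OC)C(=C[C@@H]12)C(C)(C)O[Si](CC)(CC)CC | intermediate
14 | (5S)-8-methoxy-11-(triethylsilyloxy)guaia-1(10),4(15),6,8-tetraene | C=C1CCC2=C(C)C=C(OC)C(=C[C@@H]12)C(C)(C)O[Si](CC)(CC)CC | intermediate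
15 | (5S)-11-(triethylsilyloxy)guaia-1(10),4(15),6-trien-8-one | C=C1CCC2=C(C)CC(=O)C(=C[C@@H]12)C(C)(C)O[Si](CC)(CC)CC | intermediate
16 | (4S,5R)-11-(triethylsilyloxy)guaia-1(10),6-dien-8-one (H4 cis to H5) | C[C@H]1CCC2=C(C)CC(=O)C(=C[C@@H]12)C(C)(C)O[Si](CC)(CC)CC | intermediate
17 | (4S,5S,7R)-11-(triethylsilyloxy)guai-1(10)-en-8-one (H4, H5, H7 on one face) | C[C@H]1CCC2=C(C)CC(=O)[C@H](C[C@@H]12)C(C)(C)O[Si](CC)(CC)CC | intermediate
18 | (4S,5S,7S,8S)-11-(triethylsilyloxy)guai-1(10)-en-8-ol (hydroxyl trans to the C7 branch) | O[C@H]1CC(C)=C2CC[C@H](C)[C@@H]2C[C@@H]1C(C)(C)O[Si](CC)(CC)CC | intermediate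
19 | ferulic acid | COc1cc(/C=C/C(=O)O)ccc1O | starting material
20 | tert-butyldimethylsilyl (2E)-3-[4-(tert-butyldimethylsilyloxy)-3-methoxyphenyl]prop-2-enoate (not isolated) | COc1cc(/C=C/C(=O)O[Si](C)(C)C(C)(C)C)ccc1O[Si](C)(C)C(C)(C)C | intermediate
21 | (2E)-3-[4-(tert-butyldimethylsilyloxy)-3-methoxyphenyl]prop-2-enoic acid | COc1cc(/C=C/C(=O)O)ccc1O[Si](C)(C)C(C)(C)C | intermediate
22 | mixed anhydride of 21 with 2,4,6-trichlorobenzoic acid (not isolated) | COc1cc(/C=C/C(=O)OC(=O)c2c(Cl)cc(Cl)cc2Cl)ccc1O[Si](C)(C)C(C)(C)C | intermediate
23 | (4S,5S,7S,8S)-11-(triethylsilyloxy)guai-1(10)-en-8-yl (2E)-3-[4-(tert-butyldimethylsilyloxy)-3-methoxyphenyl]prop-2-enoate | COc1cc(/C=C/C(=O)O[C@H]2CC(C)=C3CC[C@H](C)[C@@H]3C[C@@H]2C(C)(C)O[Si](CC)(CC)CC)ccc1O[Si](C)(C)C(C)(C)C | intermediate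
24 | (4S,5S,7S,8S)-11-hydroxyguai-1(10)-en-8-yl (2E)-3-(4-hydroxy-3-methoxyphenyl)prop-2-enoate | COc1cc(/C=C/C(=O)O[C@H]2CC(C)=C3CC[C@H](C)[C@@H]3C[C@@H]2C(C)(C)O)ccc1O | target

## Step count and least certain steps

Total step count: 15. Longest linear sequence: 14 steps (steps 1 to 12, 14 and 15).

Step 7 (key step). The most likely failure is insufficient enantioface selection, because the bulky C7 branch sits next to the reacting C1–C6 bond and no ligand match is known for this substitution pattern. It may be accompanied by diversion of the carbene to ipso attack and rearomatisation, since the methoxy group is para to C1. Fallback: starting from 11, the cycloaddition is run with achiral Rh2(OAc)4 in CH2Cl2, which is the most robust catalyst for this ring expansion, to give the racemic azulenone F1. This is methylenated as in step 8 to the racemic tetraene F2, and the enantiomers are separated by preparative chromatography on a cellulose-carbamate chiral stationary phase. The route is rejoined at 14.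

Step 9. The most likely failure is migration of the 1(10)-alkene into conjugation or loss of configuration at C5 by γ-enolisation, because H5 of 15 is allylic three times over and vinylogously α to C8; partial cleavage of the tertiary silyl ether under acid is a second risk. Fallback: starting from 14, the exocyclic alkene is reduced first with diimide (2-nitrobenzenesulfonohydrazide, Et3N, CH2Cl2), which should add from the α face for the reason given in step 10, to give the methoxytriene F4. Oxalic acid hydrolysis of F4 then gives 16 directly, so the most labile compound, 15, is never made. The route is rejoined at 16.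

Step 8. The most likely failure is loss of material through Lewis-acid-induced opening of the norcaradiene form toward an arene, or erosion at C5, caused by the aluminium component of the reagent. Fallback: starting from 13, Me3SiCH2MgCl with CeCl3 in THF at −78 °C (a non-basic organocerium addition) gives the β-hydroxysilane F3, and KH in THF effects the Peterson elimination, now with no ketone left to enolise. The route is rejoined at 14.

Step 10. The most likely failure is poor facial selectivity at C4, because only C6 distinguishes the two faces of the exocyclic alkene; slow isomerisation of that alkene into the ring by rhodium hydride is a second risk. Fallback: starting from 14, hydroboration with the bulkier 9-borabicyclo[3.3.1]nonane and oxidation with NaOH/H2O2 gives the primary alcohol F5 with C15 β. Tosylation (TsCl, pyridine) gives the sulfonate F6, LiBEt3H reduces it to the methoxytriene F4 already met in the step 9 fallback, and oxalic acid hydrolysis gives 16. The route is rejoined at 16.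

Step 12. The most likely failure is poor facial selectivity at C8, since the thermodynamic preference for the trans alcohol next to a very bulky group may be small in a seven-membered ring; enolisation toward C9 with alkene migration is a second risk. Fallback: starting from 17, LiBH(sec-Bu)3 in THF at −78 °C should attack from the open equatorial direction and give the cis alcohol F7. A Mitsunobu reaction of F7 with 21 (PPh3, diisopropyl azodicarboxylate, toluene) then forms the ester with inversion at C8. The route is rejoined at 23.

## Further compounds

F1 | step 7 | racemate of 13 | O=C1CCC2=C(C)C=C(OC)C(=C[C@@H]12)C(C)(C)O[Si](CC)(CC)CC.O=C1CCC2=C(C)C=C(OC)C(=C[C@H]12)C(C)(C)O[Si](CC)(CC)CC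
F2 | step 7 | racemate of 14 | C=C1CCC2=C(C)C=C(OC)C(=C[C@@H]12)C(C)(C)O[Si](CC)(CC)CC.C=C1CCC2=C(C)C=C(OC)C(=C[C@H]12)C(C)(C)O[Si](CC)(CC)CC
F3 | step 8 | 8-methoxy-11-(triethylsilyloxy)-15-(trimethylsilyl)guaia-1(10),6,8-trien-4-ol, C5 as in 13, either C4 epimer | C[Si](C)(C)CC1(O)CCC2=C(C)C=C(OC)C(=C[C@@H]12)C(C)(C)O[Si](CC)(CC)CC
F4 | step 9 | 8-methoxy-11-(triethylsilyloxy)guaia-1(10),6,8-triene, C15 β, H4 cis to H5 | C[C@H]1CCC2=C(C)C=C(OC)C(=C[C@@H]12)C(C)(C)O[Si](CC)(CC)CC
F5 | step 10 | 8-methoxy-11-(triethylsilyloxy)guaia-1(10),6,8-trien-15-ol, C15 β, H4 cis to H5 | OC[C@H]1CCC2=C(C)C=C(OC)C(=C[C@@H]12)C(C)(C)O[Si](CC)(CC)CC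
F6 | step 10 | 15-(4-methylbenzenesulfonate) of F5 | Cc1ccc(cc1)S(=O)(=O)OC[C@H]1CCC2=C(C)C=C(OC)C(=C[C@@H]12)C(C)(C)O[Si](CC)(CC)CC
F7 | step 12 | (4S,5S,7S,8R)-11-(triethylsilyloxy)guai-1(10)-en-8-ol, hydroxyl cis to the C7 branch | O[C@@H]1CC(C)=C2CC[C@H](C)[C@@H]2C[C@@H]1C(C)(C)O[Si](CC)(CC)CC
A1 | alternative 1 | (4S,5S,7R,8S)-guaia-1(10),11-dien-8-ol | O[C@H]1CC(C)=C2CC[C@H](C)[C@@H]2C[C@@H]1C(C)=C
A2 | alternative 1 | (3Z)-3-[(2S,3S)-3-methyl-2-(3-methylbut-2-en-1-yl)cyclopentylidene]butanal | O=CC/C(C)=C1/CC[C@H](C)[C@@H]1CC=C(C)C
A3 | alternative 2 | (4S)-5α,8α-epoxyguaia-1(10),6-dien-11-ol triethylsilyl ether, oxygen bridge anti to C15 | CC1=C2CC[C@H](C)[C@]23C=C(C(C)(C)O[Si](CC)(CC)CC)[C@H](C1)O3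
A4 | alternative 2 | (6S)-2-methyl-6-{4-[2-(triethylsilyloxy)propan-2-yl]furan-2-yl}hept-1-en-3-ol, either carbinol epimer | C=C(C)C(O)CC[C@H](C)c1cc(C(C)(C)O[Si](CC)(CC)CC)co1
A5 | alternative 3 | 4α-hydroxy-5αH-guaia-1(10),7(11)-dien-8-one | O=C1CC(C)=C2CC[C@](O)(C)[C@@H]2CC1=C(C)C
A6 | alternative 3 | (1(10)E,4R,5R)-4,5-epoxygermacra-1(10),7(11)-dien-8-one | C/C1=C\CC[C@@]2(C)O[C@@H]2CC(=C(C)C)C(=O)C1
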